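**Plan**

1. Retrosynthetic cuts, in order: the C=C of the acrylate that joins the two halves (Wittig) and its tertiary O–acyl bond (alcohol plus Ph3P=C=C=O); both C(sp2)–CH2OH bonds (Stille) and the second acrylate C=C (Wittig); in the lower half the butenolide C3a–C3 bond and lactone C–O (vinyl triflate plus Bu3SnCH2OH); in the upper half the C3a–O and C3–O bonds (osmylation of an exocyclic methylene, then lactonisation).
2. Both halves converge on one cyclohexanone β-keto ester, whose ring is cut at C4–C5 (aldol condensation, then hydrogenation) and at C6–C7 (Michael addition), back to 3-methylbutanal, methyl acetoacetate and 2,2-dimethoxyacetaldehyde (2-benzofuran-1(3H)-one locants: C1 lactone C=O, C3 OCH2, C6 isopropyl, C7 side chain).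
3. Enabling feature: the butenolide unit C1(=O)–C7a=C3a is a β-keto ester in disguise (C3a at the ketone level), so the ring CH2 at C4 is the nucleophilic methyl of an acetoacetate, C5 is the carbonyl carbon of an aldehyde whose α-carbon C6 carries the isopropyl group, and C7 is the β-carbon of a Knoevenagel acceptor.
4. Forward order: carbocycle first, then the common keto ester, then the butenolide half and the hydroxy-lactone half separately, then union through the tertiary ester and its alkene, then the second side chain, both CH2OH groups, and last the free acid.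
5. Stereochemistry: C6 and C7 of both halves come from one (S)-diphenylprolinol silyl ether-catalysed syn-selective Michael step; C7a and C3a of the upper half come from the equatorial ester and equatorial osmylation; both trisubstituted alkenes come from Z-selective bromo-ylide Wittig reactions followed by Stille coupling with retention.

Key step: step 2

Remark: the Knoevenagel adduct is carried forward as its E/Z mixture, since both isomers offer the same prochiral β-carbon to the enamine and the alkene is consumed in step 2.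

**Step 1**
Reactants: 1 2,2-dimethoxyacetaldehyde; 2 methyl 3-oxobutanoate
Product: 3 methyl (2Z)-2-acetyl-4,4-dimethoxybut-2-enoate (with its 2E isomer)
Conditions: piperidine (10 mol%), AcOH (10 mol%), MgSO4, CH2Cl2, 0 °C to rt
Reagents that add atoms: none
Why: Knoevenagel condensation of an active methylene compound with a non-enolisable aldehyde; no stereocentre is formed.

**Step 2**
Reactants: 3 methyl (2Z)-2-acetyl-4,4-dimethoxybut-2-enoate; 4 3-methylbutanal
Product: 6 methyl (1S,5S,6R)-6-(dimethoxymethyl)-2-oxo-5-(propan-2-yl)cyclohex-3-ene-1-carboxylate, via Michael adduct keto-aldehyde 5 (not isolated)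
Conditions: (S)-α,α-diphenylprolinol trimethylsilyl ether (10 mol%), PhCO2H (10 mol%), toluene, 0 °C to rt; then p-TsOH·H2O (20 mol%), 4 Å MS, 60 °C
Reagents that add atoms: none
Why: The amine condenses with 4 to the E-enamine, whose face anti to the CPh2(OSiMe3) group adds to the β-carbon of 3 through an acyclic synclinal transition state, and hydrolysis releases keto-aldehyde 5 (in equilibrium with its cyclic hemiacetal). Acid then enolises the methyl ketone towards its CH3, and a 6-(enolendo)-exo-trig aldol addition to the aldehyde followed by dehydration closes the carbocycle by joining the acetoacetate methyl carbon to the aldehyde carbon; step 3 saturates this bond to the C4–C5 ethano bridge. The closest known reactions are the diarylprolinol silyl ether-catalysed Michael addition of aldehydes to nitroalkenes and alkylidene malonates, and the organocatalytic Michael/aldol-condensation (Robinson-type) route to 2-oxocyclohex-3-ene-1-carboxylates from β-keto esters and enals. The isopropyl-bearing centre is set by catalyst shielding of one enamine face, the acetal-bearing centre by the syn topology of the Michael step (syn in the chain becomes trans on the ring, which is also the thermodynamic arrangement), and the ester-bearing centre settles equatorial by enolisation. The step needs C-cyclisation through the methyl group: the doubly activated CH could only close a four-membered ring, O-cyclisation to the hemiacetal or 4H-pyran is reversible while the conjugated enone is a sink, and anhydrous acid with sieves should keep the dimethyl acetal intact.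

**Step 3**
Reactants: 6 methyl (1S,5S,6R)-6-(dimethoxymethyl)-2-oxo-5-(propan-2-yl)cyclohex-3-ene-1-carboxylate
Product: 7 methyl (1S,2R,3R)-2-(dimethoxymethyl)-6-oxo-3-(propan-2-yl)cyclohexane-1-carboxylate
Conditions: H2 (1 atm), Pd/C (10 wt%), EtOAc, rt
Reagents that add atoms: none
Why: Catalytic hydrogenation of the conjugated disubstituted C=C is much faster than ketone reduction or acetal hydrogenolysis; the two ring stereocentres are untouched and the ester stays equatorial through enol equilibration.

**Step 4**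
Reactants: 7 methyl (1S,2R,3R)-2-(dimethoxymethyl)-6-oxo-3-(propan-2-yl)cyclohexane-1-carboxylate
Product: 8 methyl (5R,6R)-6-(dimethoxymethyl)-5-(propan-2-yl)-2-[(trifluoromethanesulfonyl)oxy]cyclohex-1-ene-1-carboxylate
Conditions: Tf2O, i-Pr2NEt, CH2Cl2, −78 °C
Reagents that add atoms: trifluoromethanesulfonic anhydride, O=S(=O)(OS(=O)(=O)C(F)(F)F)C(F)(F)F
Why: O-sulfonylation of the β-keto ester enolate (enol triflate formation) can only give the conjugated vinyl triflate; the epimerisable ester-bearing centre becomes sp2.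

**Step 5**
Reactants: 8 methyl (5R,6R)-6-(dimethoxymethyl)-5-(propan-2-yl)-2-[(trifluoromethanesulfonyl)oxy]cyclohex-1-ene-1-carboxylate
Product: 10 (6R,7R)-7-(dimethoxymethyl)-6-(propan-2-yl)-4,5,6,7-tetrahydro-2-benzofuran-1(3H)-one, via hydroxymethyl enoate 9 (not isolated)
Conditions: Bu3SnCH2OH, Pd(PPh3)4 (5 mol%), LiCl, 1,4-dioxane, 100 °C
Reagents that add atoms: (tributylstannyl)methanol, CCCC[Sn](CCCC)(CCCC)CO
Why: Stille coupling of the vinyl triflate with the hydroxymethyl stannane gives the Z-γ-hydroxy enoate 9, which lactonises in the flask with loss of methanol to the butenolide; both stereocentres are remote from the reacting atoms.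

**Step 6**
Reactants: 10 (6R,7R)-7-(dimethoxymethyl)-6-(propan-2-yl)-4,5,6,7-tetrahydro-2-benzofuran-1(3H)-one
Product: 11 (4R,5R)-3-oxo-5-(propan-2-yl)-1,3,4,5,6,7-hexahydro-2-benzofuran-4-carbaldehyde
Conditions: TFA/H2O/CHCl3 (1:1:4), 0 °C; used directly in step 10
Reagents that add atoms: water, O
Why: Acid-catalysed acetal hydrolysis leaves the acid-stable butenolide alone, and low temperature with short contact should limit enolisation of the α-stereocentre.

**Step 7**
Reactants: 7 methyl (1S,2R,3R)-2-(dimethoxymethyl)-6-oxo-3-(propan-2-yl)cyclohexane-1-carboxylate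
Product: 12 methyl (1S,2R,3R)-2-(dimethoxymethyl)-6-methylidene-3-(propan-2-yl)cyclohexane-1-carboxylate
Conditions: Zn, CH2Br2, TiCl4 (reagent pre-formed in THF); then 7, CH2Cl2, 0 °C to rt
Reagents that add atoms: dibromomethane, BrCBr
Why: Takai–Lombardo carbonyl methylenation uses a non-basic gem-dimetallic reagent, so the acidic ester-bearing CH should be neither deprotonated nor epimerised and the ester is not attacked.

**Step 8**
Reactants: 12 methyl (1S,2R,3R)-2-(dimethoxymethyl)-6-methylidene-3-(propan-2-yl)cyclohexane-1-carboxylate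
Product: 14 (3aS,6R,7R,7aS)-7-(dimethoxymethyl)-3a-hydroxy-6-(propan-2-yl)hexahydro-2-benzofuran-1(3H)-one, via diol ester 13 (not isolated)
Conditions: OsO4 (2 mol%), NMO, acetone/H2O (5:1), rt; then PPTS (5 mol%), CH2Cl2, rt
Reagents that add atoms: N-methylmorpholine N-oxide, C[N+]1([O-])CCOCC1; water, O
Why: In this Upjohn dihydroxylation the bulky OsO4 should approach the exocyclic methylene from the equatorial direction, away from the 1,3-diaxial hydrogens, so the tertiary OH ends equatorial and trans to the ester and the CH2OH axial and cis to it, and the primary alcohol then closes the cis-fused γ-lactone with loss of methanol.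

**Step 9**
Reactants: 14 (3aS,6R,7R,7aS)-7-(dimethoxymethyl)-3a-hydroxy-6-(propan-2-yl)hexahydro-2-benzofuran-1(3H)-one; 15 (triphenyl-λ5-phosphanylidene)ethenone, Ph3P=C=C=O
Product: 16 (3aS,6R,7R,7aS)-7-(dimethoxymethyl)-1-oxo-6-(propan-2-yl)octahydro-2-benzofuran-3a-yl 2-(triphenyl-λ5-phosphanylidene)acetate
Conditions: toluene, 100 °C
Reagents that add atoms: none
Why: Addition of the O–H bond across the cumulated ylide gives the ester-stabilised ylide under neutral conditions, which avoids base-mediated acylation of a hindered tertiary β-hydroxy lactone that could undergo retro-aldol cleavage.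

**Step 10**
Reactants: 16 (3aS,6R,7R,7aS)-7-(dimethoxymethyl)-1-oxo-6-(propan-2-yl)octahydro-2-benzofuran-3a-yl 2-(triphenyl-λ5-phosphanylidene)acetate; 11 (4R,5R)-3-oxo-5-(propan-2-yl)-1,3,4,5,6,7-hexahydro-2-benzofuran-4-carbaldehyde
Product: 18 (3aS,6R,7R,7aS)-7-(dimethoxymethyl)-1-oxo-6-(propan-2-yl)octahydro-2-benzofuran-3a-yl (2Z)-2-bromo-3-[(4S,5R)-3-oxo-5-(propan-2-yl)-1,3,4,5,6,7-hexahydro-2-benzofuran-4-yl]prop-2-enoate, via bromo ylide 17 (not isolated)
Conditions: NBS (1.0 equiv), CH2Cl2, −20 °C; then 11, rt to 40 °C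
Reagents that add atoms: N-bromosuccinimide, O=C1CCC(=O)N1Br
Why: NBS brominates the stabilised ylide and succinimide anion deprotonates the salt to bromo ylide 17, whose Wittig reaction with 11 should give the Z-α-bromo enoate (ester trans to the ring carbon, the usual selectivity of stabilised ylides) under neutral conditions that spare the β-acyloxy lactone.

**Step 11**
Reactants: 18 (the Z-α-bromoacrylate joining the two halves, acetal intact)
Product: 19 (3aS,6R,7R,7aS)-7-formyl-1-oxo-6-(propan-2-yl)octahydro-2-benzofuran-3a-yl (2Z)-2-bromo-3-[(4S,5R)-3-oxo-5-(propan-2-yl)-1,3,4,5,6,7-hexahydro-2-benzofuran-4-yl]prop-2-enoate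
Conditions: TFA/H2O/CHCl3 (1:1:4), 0 °C
Reagents that add atoms: water, O
Why: Acetal hydrolysis as in step 6; the tertiary ester, vinyl bromide and both lactones are stable to cold aqueous acid.

**Step 12**
Reactants: 19 (aldehyde of the joined halves); 20 tert-butyl 2-(triphenyl-λ5-phosphanylidene)acetate
Product: 22 the bis(vinyl bromide), 19 in which the 7-formyl group has become a (1Z)-2-bromo-3-tert-butoxy-3-oxoprop-1-en-1-yl group, via tert-butyl bromo ylide 21 (not isolated)
Conditions: 20, NBS (1.0 equiv), CH2Cl2, −20 °C; then 19, rt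
Reagents that add atoms: N-bromosuccinimide, O=C1CCC(=O)N1Br
Why: The same one-pot ylide bromination/Wittig olefination as in step 10 should set the second Z-α-bromo enoate without base.

**Step 13**
Reactants: 22 (bis(vinyl bromide))
Product: 23 the tert-butyl ester of the target (both CH2OH groups free, both acrylates 2E)
Conditions: Bu3SnCH2OH (3 equiv), Pd(PPh3)4 (10 mol%), 1,4-dioxane, 80 °C
Reagents that add atoms: (tributylstannyl)methanol, CCCC[Sn](CCCC)(CCCC)CO
Why: Twofold Stille coupling of the electron-poor vinyl bromides proceeds with retention of alkene geometry, so each CH2OH ends cis to the ring carbon, and the neutral conditions avoid β-elimination of the tertiary ester.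

**Step 14**
Reactants: 23 (tert-butyl ester of the target)
Product: 24 the target, CNP0238371.2
Conditions: TFA/CH2Cl2 (1:4), 0 °C to rt
Reagents that add atoms: none
Why: Acidolysis of the tert-butyl ester with loss of 2-methylpropene frees the acid, while the tertiary ester joining the halves should not ionise because its cation would be destabilised by the adjacent lactone carbonyl and acyloxymethyl groups.

**Compound list**

1 | 2,2-dimethoxyacetaldehyde | COC(OC)C=O | starting material
2 | methyl 3-oxobutanoate (methyl acetoacetate) | CC(=O)CC(=O)OC | starting material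
3 | methyl (2Z)-2-acetyl-4,4-dimethoxybut-2-enoate (formed with its 2E isomer) | COC(OC)/C=C(/C(C)=O)C(=O)OC | intermediate
4 | 3-methylbutanal | CC(C)CC=O | starting material
5 | methyl (3R,4R)-2-acetyl-3-(dimethoxymethyl)-4-formyl-5-methylhexanoate (C-2 epimers, in equilibrium with its cyclic hemiacetal) | O=C[C@H](C(C)C)[C@@H](C(OC)OC)C(C(=O)OC)C(C)=O | intermediate (not isolated)
6 | methyl (1S,5S,6R)-6-(dimethoxymethyl)-2-oxo-5-(propan-2-yl)cyclohex-3-ene-1-carboxylate | COC(OC)[C@H]1[C@H](C(=O)OC)C(=O)C=C[C@@H]1C(C)C | intermediate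
7 | methyl (1S,2R,3R)-2-(dimethoxymethyl)-6-oxo-3-(propan-2-yl)cyclohexane-1-carboxylate | COC(OC)[C@H]1[C@H](C(=O)OC)C(=O)CC[C@@H]1C(C)C | intermediate
8 | methyl (5R,6R)-6-(dimethoxymethyl)-5-(propan-2-yl)-2-[(trifluoromethanesulfonyl)oxy]cyclohex-1-ene-1-carboxylate | COC(OC)[C@H]1C(C(=O)OC)=C(OS(=O)(=O)C(F)(F)F)CC[C@@H]1C(C)C | intermediate
9 | methyl (5R,6R)-6-(dimethoxymethyl)-2-(hydroxymethyl)-5-(propan-2-yl)cyclohex-1-ene-1-carboxylate | COC(OC)[C@H]1C(C(=O)OC)=C(CO)CC[C@@H]1C(C)C | intermediate (not isolated)
10 | (6R,7R)-7-(dimethoxymethyl)-6-(propan-2-yl)-4,5,6,7-tetrahydro-2-benzofuran-1(3H)-one | COC(OC)[C@H]1C2=C(CC[C@@H]1C(C)C)COC2=O | intermediate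
11 | (4R,5R)-3-oxo-5-(propan-2-yl)-1,3,4,5,6,7-hexahydro-2-benzofuran-4-carbaldehyde | O=C[C@H]1C2=C(CC[C@@H]1C(C)C)COC2=O | intermediate
12 | methyl (1S,2R,3R)-2-(dimethoxymethyl)-6-methylidene-3-(propan-2-yl)cyclohexane-1-carboxylate | COC(OC)[C@H]1[C@H](C(=O)OC)C(=C)CC[C@@H]1C(C)C | intermediate
13 | methyl (1S,2R,3R,6S)-2-(dimethoxymethyl)-6-hydroxy-6-(hydroxymethyl)-3-(propan-2-yl)cyclohexane-1-carboxylate | COC(OC)[C@H]1[C@H](C(=O)OC)[C@](O)(CO)CC[C@@H]1C(C)C | intermediate (not isolated)
14 | (3aS,6R,7R,7aS)-7-(dimethoxymethyl)-3a-hydroxy-6-(propan-2-yl)hexahydro-2-benzofuran-1(3H)-one | CC(C)[C@H]1CC[C@@]2(O)COC(=O)[C@H]2[C@@H]1C(OC)OC | intermediate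
15 | (triphenyl-λ5-phosphanylidene)ethenone, Ph3P=C=C=O | O=C=C=P(c1ccccc1)(c1ccccc1)c1ccccc1 | starting material
16 | (3aS,6R,7R,7aS)-7-(dimethoxymethyl)-1-oxo-6-(propan-2-yl)octahydro-2-benzofuran-3a-yl 2-(triphenyl-λ5-phosphanylidene)acetate | CC(C)[C@H]1CC[C@@]2(OC(=O)C=P(c3ccccc3)(c3ccccc3)c3ccccc3)COC(=O)[C@H]2[C@@H]1C(OC)OC | intermediate
17 | (3aS,6R,7R,7aS)-7-(dimethoxymethyl)-1-oxo-6-(propan-2-yl)octahydro-2-benzofuran-3a-yl 2-bromo-2-(triphenyl-λ5-phosphanylidene)acetate | CC(C)[C@H]1CC[C@@]2(OC(=O)C(Br)=P(c3ccccc3)(c3ccccc3)c3ccccc3)COC(=O)[C@H]2[C@@H]1C(OC)OC | intermediate (not isolated)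
18 | (3aS,6R,7R,7aS)-7-(dimethoxymethyl)-1-oxo-6-(propan-2-yl)octahydro-2-benzofuran-3a-yl (2Z)-2-bromo-3-[(4S,5R)-3-oxo-5-(propan-2-yl)-1,3,4,5,6,7-hexahydro-2-benzofuran-4-yl]prop-2-enoate | CC(C)[C@H]1CC[C@@]2(OC(=O)/C(Br)=C/[C@H]3C4=C(CC[C@@H]3C(C)C)COC4=O)COC(=O)[C@H]2[C@@H]1C(OC)OC | intermediate
19 | (3aS,6R,7R,7aS)-7-formyl-1-oxo-6-(propan-2-yl)octahydro-2-benzofuran-3a-yl (2Z)-2-bromo-3-[(4S,5R)-3-oxo-5-(propan-2-yl)-1,3,4,5,6,7-hexahydro-2-benzofuran-4-yl]prop-2-enoate | CC(C)[C@H]1CC[C@@]2(OC(=O)/C(Br)=C/[C@H]3C4=C(CC[C@@H]3C(C)C)COC4=O)COC(=O)[C@H]2[C@@H]1C=O | intermediate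
20 | tert-butyl 2-(triphenyl-λ5-phosphanylidene)acetate | CC(C)(C)OC(=O)C=P(c1ccccc1)(c1ccccc1)c1ccccc1 | starting material
21 | tert-butyl 2-bromo-2-(triphenyl-λ5-phosphanylidene)acetate | CC(C)(C)OC(=O)C(Br)=P(c1ccccc1)(c1ccccc1)c1ccccc1 | intermediate (not isolated)
22 | bis(vinyl bromide): 19 with the 7-formyl group replaced by a (1Z)-2-bromo-3-tert-butoxy-3-oxoprop-1-en-1-yl group (ring stereocentres as in 14 and 11) | CC(C)[C@H]1CC[C@@]2(OC(=O)/C(Br)=C/[C@H]3C4=C(CC[C@@H]3C(C)C)COC4=O)COC(=O)[C@H]2[C@@H]1/C=C(\Br)C(=O)OC(C)(C)C | intermediate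
23 | tert-butyl ester of the target: both bromines of 22 replaced by CH2OH, both acrylates 2E | CC(C)[C@H]1CC[C@@]2(OC(=O)/C(=C/[C@H]3C4=C(CC[C@@H]3C(C)C)COC4=O)CO)COC(=O)[C@H]2[C@@H]1/C=C(\CO)C(=O)OC(C)(C)C | intermediate
24 | CNP0238371.2: the (2E)-2-(hydroxymethyl)acrylic acid on C-7 of the upper hydroxy-lactone half, whose 3a-oxygen is esterified by the (2E)-2-(hydroxymethyl)-3-(butenolide-4-yl)acrylic acid of the lower half | CC(C)[C@H]1CC[C@@]2(OC(=O)/C(=C/[C@H]3C4=C(CC[C@@H]3C(C)C)COC4=O)CO)COC(=O)[C@H]2[C@@H]1/C=C(\CO)C(=O)O | target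

**Step count and risks**

Total step count: 14. Longest linear sequence: 11 steps (1, 2, 3, 7, 8, 9, 10, 11, 12, 13, 14); the branch through steps 4 to 6 joins at step 10 and is equally long.

Three steps most likely to fail:

Step 2. The configuration next to the aldehyde may be lost while the Michael adduct waits for the acid-promoted cyclodehydration (enolisation, or reversible dehydration to a 4H-pyran), and the dimethyl acetal may be partly cleaved by the same acid. The fallback closes the ring by olefination instead of acid-mediated aldol condensation. It sets out from 1: Knoevenagel condensation with the known reagent methyl 4-(diethoxyphosphoryl)-3-oxobutanoate gives methyl (2Z)-2-[(diethoxyphosphoryl)acetyl]-4,4-dimethoxybut-2-enoate F1. The same amine-catalysed Michael addition of 4 gives methyl (3R,4R)-2-[(diethoxyphosphoryl)acetyl]-3-(dimethoxymethyl)-4-formyl-5-methylhexanoate F2. Its dianion (NaH, 2.1 equiv, THF, −20 to 0 °C) undergoes intramolecular Horner–Wadsworth–Emmons olefination, forming the same ring bond without acid and at low temperature, and the route is rejoined at 6.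

Step 8. Osmylation may take place from the axial face of the exocyclic alkene, which would put the tertiary OH cis to the ester and the CH2OH out of reach for a cis-fused lactone. The fallback uses an oxidant with the opposite facial preference followed by inversion. It sets out from 12: m-CPBA (NaHCO3, CH2Cl2), which prefers the axial face of methylenecyclohexanes, gives methyl 5-(dimethoxymethyl)-6-(propan-2-yl)-1-oxaspiro[2.5]octane-4-carboxylate with the epoxide oxygen cis to the ester, F3. Dilute aqueous HClO4 in THF opens the protonated epoxide at the tertiary carbon with inversion, hydrolyses the acetal and allows lactonisation, giving 7a-hydroxy-3-oxo-5-(propan-2-yl)octahydro-2-benzofuran-4-carbaldehyde (stereocentres as in 14) F4. Trimethyl orthoformate with PPTS in MeOH restores the dimethyl acetal, and the route is rejoined at 14.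

Step 9. Addition of the hindered tertiary alcohol to the cumulated ylide may be slow, and prolonged heating could bring retro-aldol opening or dehydration of the β-hydroxy lactone. The fallback builds the ylide stepwise. It sets out from 14: bromoacetyl bromide with pyridine (CH2Cl2, 0 °C) gives the 3a-O-bromoacetate of 14, F5. PPh3 in toluene gives the corresponding (acyloxycarbonylmethyl)triphenylphosphonium bromide F6. Shaking with aqueous NaHCO3 deprotonates the salt, and the route is rejoined at 16.

**Further compounds**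

F1 | step 2 | methyl (2Z)-2-[(diethoxyphosphoryl)acetyl]-4,4-dimethoxybut-2-enoate | COC(OC)/C=C(/C(=O)CP(=O)(OCC)OCC)C(=O)OC
F2 | step 2 | methyl (3R,4R)-2-[(diethoxyphosphoryl)acetyl]-3-(dimethoxymethyl)-4-formyl-5-methylhexanoate | O=C[C@H](C(C)C)[C@@H](C(OC)OC)C(C(=O)OC)C(=O)CP(=O)(OCC)OCC
F3 | step 8 | methyl 5-(dimethoxymethyl)-6-(propan-2-yl)-1-oxaspiro[2.5]octane-4-carboxylate, epoxide oxygen cis to the ester, other centres as in 12 | COC(OC)[C@H]1[C@H](C(=O)OC)[C@@]2(CO2)CC[C@@H]1C(C)C
F4 | step 8 | 7a-hydroxy-3-oxo-5-(propan-2-yl)octahydro-2-benzofuran-4-carbaldehyde, stereocentres as in 14 | CC(C)[C@H]1CC[C@@]2(O)COC(=O)[C@H]2[C@@H]1C=O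
F5 | step 9 | (3aS,6R,7R,7aS)-7-(dimethoxymethyl)-1-oxo-6-(propan-2-yl)octahydro-2-benzofuran-3a-yl 2-bromoacetate | CC(C)[C@H]1CC[C@@]2(OC(=O)CBr)COC(=O)[C@H]2[C@@H]1C(OC)OC
F6 | step 9 | {2-[(3aS,6R,7R,7aS)-7-(dimethoxymethyl)-1-oxo-6-(propan-2-yl)octahydro-2-benzofuran-3a-yl]oxy-2-oxoethyl}triphenylphosphonium bromide | CC(C)[C@H]1CC[C@@]2(OC(=O)C[P+](c3ccccc3)(c3ccccc3)c3ccccc3)COC(=O)[C@H]2[C@@H]1C(OC)OC.[Br-]
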